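**Retrosynthetic overview**
1. The dienone hides a methyl tetronate: the ether oxygen on C4, C4 itself, C5 with its enol methoxy group, C6 and the carbonyl carbon C1 are the five ring atoms of a 4-methoxyfuran-2(5H)-one, and the remaining ring carbons C2 (allyl) and C3 are a vinyl group on C4.
2. Key disconnection C1–C2: the carbocycle is closed from iodovinyl tetronate 16 by iodine–lithium exchange and attack of the vinyllithium on the lactone carbonyl; the lactone opens in the same step and the freed C4 alkoxide is methylated.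
3. The tetronate ring comes from (Z)-β-iodoenone 11 by 1,2-addition of lithiated methyl propiolate (C4 set against C8) and methoxide addition/lactonisation.
4. The iodoenone comes from Weinreb amide 6 and pent-1-en-4-yne (ynone, then conjugate addition of HI); C8 is bought in methyl (2S)-3-bromo-2-methylpropanoate and joined to silylated 4-bromo-2-methoxyphenol by Negishi coupling.
5. Ring order: arene (bought), butenolide (step 7), cyclohexadienone (step 8, with opening of the butenolide); desilylation ends the route.

Key step: step 8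

Assumption: the phenol is carried as a triisopropylsilyl ether, because an aryl tert-butyldimethylsilyl ether is expected to be cleaved by the methoxide of step 7; locants in the text are those of the dienone (C1 carbonyl, C2 allyl-bearing, C3, C4 quaternary, C5 enol ether carbon, C6; C8 side-chain methine, C7 benzylic CH2).

**Route**

Step 1
Reactants: 1 4-bromo-2-methoxyphenol
Product: 2 (4-bromo-2-methoxyphenoxy)triisopropylsilane
Conditions: TIPSCl, imidazole, DMF, 25 °C
Reagents that add atoms: chlorotriisopropylsilane, CC(C)[Si](Cl)(C(C)C)C(C)C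
Why: Imidazole-assisted O-silylation of the phenol; the triisopropylsilyl ether tolerates the organometallic steps, resists the catalytic methoxide of step 7 far better than a smaller silyl ether, and is still removed by fluoride at the end.

Step 2
Reactants: 3 methyl (2S)-3-bromo-2-methylpropanoate; 2 (4-bromo-2-methoxyphenoxy)triisopropylsilane
Product: 5 methyl (2R)-3-[3-methoxy-4-(triisopropylsilyloxy)phenyl]-2-methylpropanoate, via organozinc bromide 4 (not isolated)
Conditions: 3, Zn dust, LiCl, THF, 50 °C; then 2, Pd(OAc)2 (cat.), SPhos (2-dicyclohexylphosphino-2',6'-dimethoxybiphenyl, cat.), THF, 25 → 50 °C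
Reagents that add atoms: none
Why: Zinc insertion into the primary C–Br bond and Negishi cross-coupling of the alkylzinc bromide with the aryl bromide; the stereocentre is β to zinc and takes no part, so the (S)-bromoester gives the (R)-ester with unchanged geometry (the descriptor changes only because the ester carbon now outranks the CH2 group).

Step 3
Reactants: 5 methyl (2R)-3-[3-methoxy-4-(triisopropylsilyloxy)phenyl]-2-methylpropanoate
Product: 6 (2R)-N-methoxy-3-[3-methoxy-4-(triisopropylsilyloxy)phenyl]-N,2-dimethylpropanamide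
Conditions: MeNH(OMe)·HCl, i-PrMgCl, THF, −20 → 0 °C
Reagents that add atoms: N,O-dimethylhydroxylamine hydrochloride, CNOC.Cl
Why: Weinreb amide synthesis by aminolysis of the ester with the chloromagnesium amide of N,O-dimethylhydroxylamine; this amide is too weak a base to enolise the ester at low temperature, so C8 is kept.

Step 4
Reactants: 7 pent-1-en-4-yne; 6 (2R)-N-methoxy-3-[3-methoxy-4-(triisopropylsilyloxy)phenyl]-N,2-dimethylpropanamide
Product: 10 (2R)-1-[3-methoxy-4-(triisopropylsilyloxy)phenyl]-2-methyloct-7-en-4-yn-3-one, via lithium acetylide 8 (not isolated), via tetrahedral lithium adduct 9 (not isolated)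
Conditions: 7 (2 equiv), n-BuLi, THF, −78 °C; then 6, −78 → −20 °C; inverse quench into cold 1 M HCl
Reagents that add atoms: none
Why: Weinreb ketone synthesis: the acetylide adds only once because the N-methoxy chelate 9 persists until the quench, and the cold acidic inverse quench protonates the released amine and keeps base away from the doubly activated CH2 of the skipped enynone.

Step 5
Reactants: 10 (2R)-1-[3-methoxy-4-(triisopropylsilyloxy)phenyl]-2-methyloct-7-en-4-yn-3-one
Product: 11 (2R,4Z)-5-iodo-1-[3-methoxy-4-(triisopropylsilyloxy)phenyl]-2-methylocta-4,7-dien-3-one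
Conditions: NaI, AcOH, 25 °C, dark
Reagents that add atoms: sodium iodide, [Na+].[I-]
Why: Conjugate hydroiodination of the ynone: iodide adds to the β-carbon and the allenol is protonated anti to iodine, which should give under kinetic control the Z-β-iodoenone with iodine cis to the carbonyl, while the acidic medium leaves the skipped diene and C8 alone.

Step 6
Reactants: 12 methyl prop-2-ynoate (methyl propiolate); 11 (2R,4Z)-5-iodo-1-[3-methoxy-4-(triisopropylsilyloxy)phenyl]-2-methylocta-4,7-dien-3-one
Product: 14 methyl (4R,5Z)-4-hydroxy-6-iodo-4-{(2R)-1-[3-methoxy-4-(triisopropylsilyloxy)phenyl]propan-2-yl}nona-5,8-dien-2-ynoate, via lithiated methyl propiolate 13 (not isolated)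
Conditions: 12, LiN(SiMe3)2, THF, −78 °C; then 11, −78 °C; AcOH quench at −78 °C; chromatographic separation of the C4 epimers
Reagents that add atoms: none
Why: 1,2-Addition of a lithium alkynide to the ketone; C4 is set by Felkin–Anh control from C8 (arylmethyl group anti to the incoming alkynide, which passes the C8 hydrogen), which should favour the required (4R) epimer only modestly because methyl and arylmethyl differ little in size, so the epimers are separated and the cold acidic quench forestalls retro-addition.

Step 7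
Reactants: 14 methyl (4R,5Z)-4-hydroxy-6-iodo-4-{(2R)-1-[3-methoxy-4-(triisopropylsilyloxy)phenyl]propan-2-yl}nona-5,8-dien-2-ynoate
Product: 16 (5R)-5-[(1Z)-2-iodopenta-1,4-dien-1-yl]-4-methoxy-5-{(2R)-1-[3-methoxy-4-(triisopropylsilyloxy)phenyl]propan-2-yl}furan-2(5H)-one, via methoxide adduct 15 (not isolated)
Conditions: NaOMe (0.3 equiv), MeOH–THF, 0 → 25 °C; AcOH
Reagents that add atoms: methanol, CO
Why: Classical methyl tetronate synthesis from a 4-hydroxy-2-ynoate: methoxide adds to the β-carbon of the ynoate, the E adduct 15 has the ester cis to the tertiary hydroxyl and lactonises with return of methoxide, so a catalytic amount of base suffices, which spares the hindered aryl silyl ether; C4 and C8 are not touched.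

Step 8
Reactants: 16 (5R)-5-[(1Z)-2-iodopenta-1,4-dien-1-yl]-4-methoxy-5-{(2R)-1-[3-methoxy-4-(triisopropylsilyloxy)phenyl]propan-2-yl}furan-2(5H)-one
Product: 20 (4R)-4,5-dimethoxy-4-{(2R)-1-[3-methoxy-4-(triisopropylsilyloxy)phenyl]propan-2-yl}-2-(prop-2-en-1-yl)cyclohexa-2,5-dien-1-one, via vinyllithium 17 (not isolated), via bridged lithium alkoxide 18 (not isolated), via lithium dienone alkoxide 19 (not isolated)
Conditions: t-BuLi (2.0 equiv, slow addition), THF–Et2O–pentane 4:1:1, −100 °C; → −78 °C; MeOTf (3 equiv), −78 → 0 °C; aq. NaHCO3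
Reagents that add atoms: methyl trifluoromethanesulfonate, COS(=O)(=O)C(F)(F)F
Why: Proposed new method: t-BuLi at −100 °C should convert the vinyl iodide into vinyllithium 17 with the alkene geometry intact (the second equivalent consumes the t-BuI formed), and because C2 then sits cis to C4 and only two bonds away from it, the carbanion can fold across one face of the five-membered lactone and bond to its carbonyl carbon C1, which produces the oxygen-bridged bicyclic hemiketal alkoxide 18; this strained 7-oxanorbornadiene should collapse at once by expelling the ring oxygen from C1, so that the lactone becomes the C1 ketone of the dienone and the oxygen stays on C4 as lithium alkoxide 19, which is then O-methylated by methyl triflate. The nearest precedents are the Parham cyclisation (halogen–lithium exchange followed by intramolecular acylation) and the Hauser–Kraus annulation (carbanion addition to a lactone carbonyl with departure of the ring oxygen as an alkoxide); what has no precedent is the conversion of a butenolide into a carbocycle by a vinyllithium attached to the butenolide's own C5. The six-membered carbocycle is closed by 6-exo-trig attack on the carbonyl (5-exo-trig if the path through the ring oxygen is counted), and the butenolide is opened in the same operation. The product gains no stereocentre: the bridgehead C1 of 18 is lost again on ring opening, and C4 keeps its configuration because the bond between C4 and its oxygen is not touched at any point. Two rate orders are needed, exchange ahead of any attack of t-BuLi on the lactone or on C6–H (served by the iodide, the temperature and slow addition of exactly two equivalents) and ring closure ahead of proton transfer to the vinyllithium (served by the short tether). Site selectivity is built into the substrate, since the Z geometry from step 5 puts lithium where only C1 is within reach, and the enol ether at C5 and the ketone at C1 appear in their final places without any regioselective methylation.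

Step 9
Reactants: 20 (4R)-4,5-dimethoxy-4-{(2R)-1-[3-methoxy-4-(triisopropylsilyloxy)phenyl]propan-2-yl}-2-(prop-2-en-1-yl)cyclohexa-2,5-dien-1-one
Product: 21 (4R)-4-[(2R)-1-(4-hydroxy-3-methoxyphenyl)propan-2-yl]-4,5-dimethoxy-2-(prop-2-en-1-yl)cyclohexa-2,5-dien-1-one
Conditions: Bu4NF, AcOH, THF, 0 °C
Reagents that add atoms: none
Why: Fluoride-induced cleavage of the aryl silyl ether, buffered with acetic acid so that neither phenoxide nor fluoride acts as a base on the dienone; no carbon stereocentre is involved.

**Compound list**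
1 | 4-bromo-2-methoxyphenol | COc1cc(Br)ccc1O | starting material
2 | (4-bromo-2-methoxyphenoxy)triisopropylsilane | COc1cc(Br)ccc1O[Si](C(C)C)(C(C)C)C(C)C | intermediate
3 | methyl (2S)-3-bromo-2-methylpropanoate | COC(=O)[C@H](C)CBr | starting material
4 | [(2S)-3-methoxy-2-methyl-3-oxopropyl]zinc bromide (not isolated) | COC(=O)[C@H](C)C[Zn]Br | intermediate
5 | methyl (2R)-3-[3-methoxy-4-(triisopropylsilyloxy)phenyl]-2-methylpropanoate | COC(=O)[C@H](C)Cc1ccc(O[Si](C(C)C)(C(C)C)C(C)C)c(OC)c1 | intermediate
6 | (2R)-N-methoxy-3-[3-methoxy-4-(triisopropylsilyloxy)phenyl]-N,2-dimethylpropanamide | CON(C)C(=O)[C@H](C)Cc1ccc(O[Si](C(C)C)(C(C)C)C(C)C)c(OC)c1 | intermediate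
7 | pent-1-en-4-yne | C=CCC#C | starting material
8 | lithium pent-4-en-1-yn-1-ide (not isolated) | [Li]C#CCC=C | intermediate
9 | lithium (2R,3RS)-3-[methoxy(methyl)amino]-1-[3-methoxy-4-(triisopropylsilyloxy)phenyl]-2-methyloct-7-en-4-yn-3-olate (not isolated) | C=CCC#CC(O[Li])(N(C)OC)[C@H](C)Cc1ccc(O[Si](C(C)C)(C(C)C)C(C)C)c(OC)c1 | intermediate
10 | (2R)-1-[3-methoxy-4-(triisopropylsilyloxy)phenyl]-2-methyloct-7-en-4-yn-3-one | C=CCC#CC(=O)[C@H](C)Cc1ccc(O[Si](C(C)C)(C(C)C)C(C)C)c(OC)c1 | intermediate
11 | (2R,4Z)-5-iodo-1-[3-methoxy-4-(triisopropylsilyloxy)phenyl]-2-methylocta-4,7-dien-3-one | C=CC/C(I)=C/C(=O)[C@H](C)Cc1ccc(O[Si](C(C)C)(C(C)C)C(C)C)c(OC)c1 | intermediate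
12 | methyl prop-2-ynoate (methyl propiolate) | COC(=O)C#C | starting material
13 | lithium 3-methoxy-3-oxoprop-1-yn-1-ide (not isolated) | COC(=O)C#C[Li] | intermediate
14 | methyl (4R,5Z)-4-hydroxy-6-iodo-4-{(2R)-1-[3-methoxy-4-(triisopropylsilyloxy)phenyl]propan-2-yl}nona-5,8-dien-2-ynoate | COC(=O)C#C[C@](O)(/C=C(\I)CC=C)[C@H](C)Cc1ccc(O[Si](C(C)C)(C(C)C)C(C)C)c(OC)c1 | intermediate
15 | methyl (2E,4R,5Z)-4-hydroxy-6-iodo-3-methoxy-4-{(2R)-1-[3-methoxy-4-(triisopropylsilyloxy)phenyl]propan-2-yl}nona-2,5,8-trienoate (not isolated) | COC(=O)/C=C(/OC)[C@](O)(/C=C(\I)CC=C)[C@H](C)Cc1ccc(O[Si](C(C)C)(C(C)C)C(C)C)c(OC)c1 | intermediate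
16 | (5R)-5-[(1Z)-2-iodopenta-1,4-dien-1-yl]-4-methoxy-5-{(2R)-1-[3-methoxy-4-(triisopropylsilyloxy)phenyl]propan-2-yl}furan-2(5H)-one | COC1=CC(=O)O[C@@]1(/C=C(\I)CC=C)[C@H](C)Cc2ccc(O[Si](C(C)C)(C(C)C)C(C)C)c(OC)c2 | intermediate
17 | (5R)-5-[(1E)-2-lithiopenta-1,4-dien-1-yl]-4-methoxy-5-{(2R)-1-[3-methoxy-4-(triisopropylsilyloxy)phenyl]propan-2-yl}furan-2(5H)-one, lithium cis to C5 of the furanone as iodine was in 16 (not isolated) | COC1=CC(=O)O[C@@]1(/C=C(\[Li])CC=C)[C@H](C)Cc2ccc(O[Si](C(C)C)(C(C)C)C(C)C)c(OC)c2 | intermediate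
18 | lithium (1R,4R)-5-methoxy-4-{(2R)-1-[3-methoxy-4-(triisopropylsilyloxy)phenyl]propan-2-yl}-2-(prop-2-en-1-yl)-7-oxabicyclo[2.2.1]hepta-2,5-dien-1-olate (not isolated) | [Li]O[C@@]12C(CC=C)=C[C@@](O1)(C(OC)=C2)[C@H](C)Cc3ccc(O[Si](C(C)C)(C(C)C)C(C)C)c(OC)c3 | intermediate
19 | lithium alkoxide of (4R)-4-hydroxy-5-methoxy-4-{(2R)-1-[3-methoxy-4-(triisopropylsilyloxy)phenyl]propan-2-yl}-2-(prop-2-en-1-yl)cyclohexa-2,5-dien-1-one (not isolated) | C=CCC1=C[C@](O[Li])([C@H](C)Cc2ccc(O[Si](C(C)C)(C(C)C)C(C)C)c(OC)c2)C(OC)=CC1=O | intermediate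
20 | (4R)-4,5-dimethoxy-4-{(2R)-1-[3-methoxy-4-(triisopropylsilyloxy)phenyl]propan-2-yl}-2-(prop-2-en-1-yl)cyclohexa-2,5-dien-1-one | C=CCC1=C[C@](OC)([C@H](C)Cc2ccc(O[Si](C(C)C)(C(C)C)C(C)C)c(OC)c2)C(OC)=CC1=O | intermediate
21 | (4R)-4-[(2R)-1-(4-hydroxy-3-methoxyphenyl)propan-2-yl]-4,5-dimethoxy-2-(prop-2-en-1-yl)cyclohexa-2,5-dien-1-one | C=CCC1=C[C@](OC)([C@H](C)Cc2ccc(O)c(OC)c2)C(OC)=CC1=O | target

**Step count**
Total: 9 steps. Longest linear sequence: 9 steps (1 → 21); 3, 7 and 12 are bought and enter in steps 2, 4 and 6.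

**Steps most likely to fail**

1. Step 8 (new ring transfer). The folded, strained transition state for attack across the butenolide may be out of reach. Vinyllithium 17 would then be quenched by proton transfer (from C6–H or a bis-allylic CH2), or t-BuLi would add to the lactone before exchange, so that iodine is lost without ring closure. The bridged alkoxide 18 might also be methylated before it opens. The fallback uses known reaction types and avoids the bridged attack by acylating on an open-chain ester; it sets out from 14 and comes back at 20.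
 - The tertiary alcohol is methylated under non-basic conditions, so that retro-addition cannot start (MeOTf, 2,6-di-tert-butyl-4-methylpyridine, CH2Cl2), to give methyl (4R,5Z)-6-iodo-4-methoxy-4-{(2R)-1-[3-methoxy-4-(triisopropylsilyloxy)phenyl]propan-2-yl}nona-5,8-dien-2-ynoate F1.
 - Methoxide-catalysed conjugate addition of methanol (NaOMe, MeOH), with equilibration and separation of the double-bond isomers, gives methyl (2E,4R,5Z)-6-iodo-3,4-dimethoxy-4-{(2R)-1-[3-methoxy-4-(triisopropylsilyloxy)phenyl]propan-2-yl}nona-2,5,8-trienoate F2, in which the ester is cis to C4. The 2Z isomer cannot close and is returned to the equilibration.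
 - Iodine–lithium exchange (t-BuLi, 2 equiv, THF, −100 °C) gives methyl (2E,4R,5E)-6-lithio-3,4-dimethoxy-4-{(2R)-1-[3-methoxy-4-(triisopropylsilyloxy)phenyl]propan-2-yl}nona-2,5,8-trienoate F3 (lithium cis to C4). It acylates itself on the ester through an unstrained six-membered transition state (Parham-type cycloacylation) and, after loss of methoxide, gives 20.

2. Step 6 (C4 stereocentre). Methyl and arylmethyl on C8 differ little in size, so facial discrimination at the ketone may be weak. The tertiary alkoxide can also revert to ketone and alkynide on warming, which would erode yield and ratio. The fallback sets out from 11 and comes back at 16, so that step 7 is no longer needed; it uses a bulkier sp2 nucleophile whose adduct is trapped irreversibly.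
 - Methyl (E)-3-methoxyacrylate is lithiated at C3 (LiN(i-Pr)2, THF, −90 °C) to methyl (2E)-3-lithio-3-methoxyprop-2-enoate F4 (lithium cis to the ester).
 - Addition to 11 gives methyl (2E,4R,5Z)-6-iodo-4-(lithiooxy)-3-methoxy-4-{(2R)-1-[3-methoxy-4-(triisopropylsilyloxy)phenyl]propan-2-yl}nona-2,5,8-trienoate F5. Its alkoxide lies cis to the ester and lactonises in the flask with loss of methoxide to give tetronate 16.
 - The bulkier reagent should respond more strongly to the Felkin–Anh bias; the C4 epimers are separated at the tetronate stage.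

3. Step 4 (skipped enynone). The CH2 between the ynone and the vinyl group may undergo prototropic shift to a conjugated allenyl or dienyl ketone during quench and chromatography. The released N,O-dimethylhydroxylamine may also add to the ynone. The fallback sets out from 6 and comes back at 11 without passing through any ynone, so steps 4 and 5 are both replaced.
 - Reduction of 6 (i-Bu2AlH, THF, −78 °C) gives (2R)-3-[3-methoxy-4-(triisopropylsilyloxy)phenyl]-2-methylpropanal F6, used crude.
 - Addition of lithium acetylide 8 (THF, −78 °C) gives (2R,3RS)-1-[3-methoxy-4-(triisopropylsilyloxy)phenyl]-2-methyloct-7-en-4-yn-3-ol F7; the mixture of carbinol epimers is of no consequence.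
 - Hydroxyl-directed trans-hydroalumination (NaAlH2(OCH2CH2OCH3)2, THF, 0 °C) and iodinolysis in the same flask (I2, −78 °C) place iodine on the distal alkyne carbon, cis to the carbinol, and give (2R,3RS,4Z)-5-iodo-1-[3-methoxy-4-(triisopropylsilyloxy)phenyl]-2-methylocta-4,7-dien-3-ol F8.
 - Oxidation (Dess–Martin periodinane, NaHCO3, CH2Cl2) gives 11.

Further compounds
F1 | step 8 | methyl (4R,5Z)-6-iodo-4-methoxy-4-{(2R)-1-[3-methoxy-4-(triisopropylsilyloxy)phenyl]propan-2-yl}nona-5,8-dien-2-ynoate | COC(=O)C#C[C@](OC)(/C=C(\I)CC=C)[C@H](C)Cc1ccc(O[Si](C(C)C)(C(C)C)C(C)C)c(OC)c1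
F2 | step 8 | methyl (2E,4R,5Z)-6-iodo-3,4-dimethoxy-4-{(2R)-1-[3-methoxy-4-(triisopropylsilyloxy)phenyl]propan-2-yl}nona-2,5,8-trienoate | COC(=O)/C=C(/OC)[C@](OC)(/C=C(\I)CC=C)[C@H](C)Cc1ccc(O[Si](C(C)C)(C(C)C)C(C)C)c(OC)c1
F3 | step 8 | methyl (2E,4R,5E)-6-lithio-3,4-dimethoxy-4-{(2R)-1-[3-methoxy-4-(triisopropylsilyloxy)phenyl]propan-2-yl}nona-2,5,8-trienoate | COC(=O)/C=C(/OC)[C@](OC)(/C=C(\[Li])CC=C)[C@H](C)Cc1ccc(O[Si](C(C)C)(C(C)C)C(C)C)c(OC)c1
F4 | step 6 | methyl (2E)-3-lithio-3-methoxyprop-2-enoate | COC(=O)/C=C(\[Li])OC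
F5 | step 6 | methyl (2E,4R,5Z)-6-iodo-4-(lithiooxy)-3-methoxy-4-{(2R)-1-[3-methoxy-4-(triisopropylsilyloxy)phenyl]propan-2-yl}nona-2,5,8-trienoate | COC(=O)/C=C(/OC)[C@](O[Li])(/C=C(\I)CC=C)[C@H](C)Cc1ccc(O[Si](C(C)C)(C(C)C)C(C)C)c(OC)c1
F6 | step 4 | (2R)-3-[3-methoxy-4-(triisopropylsilyloxy)phenyl]-2-methylpropanal | O=C[C@H](C)Cc1ccc(O[Si](C(C)C)(C(C)C)C(C)C)c(OC)c1
F7 | step 4 | (2R,3RS)-1-[3-methoxy-4-(triisopropylsilyloxy)phenyl]-2-methyloct-7-en-4-yn-3-ol | C=CCC#CC(O)[C@H](C)Cc1ccc(O[Si](C(C)C)(C(C)C)C(C)C)c(OC)c1
F8 | step 4 | (2R,3RS,4Z)-5-iodo-1-[3-methoxy-4-(triisopropylsilyloxy)phenyl]-2-methylocta-4,7-dien-3-ol | C=CC/C(I)=C/C(O)[C@H](C)Cc1ccc(O[Si](C(C)C)(C(C)C)C(C)C)c(OC)c1
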